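**Retrosynthetic overview**
- The benzene ring A and the pyran ring C are disconnected together: an intramolecular Diels–Alder reaction of a Chan-type 1-alkoxy-1,3-bis(silyloxy)-2-methoxydiene (from an α-methoxyacetoacetate ester) with a tethered terminal alkyne, followed by loss of silanol, gives the chroman directly.
- The ester comes from (S)-2-aryl-pent-4-yn-1-ol and methyl 2-methoxy-3-oxobutanoate (made from methyl methoxyacetate).
- The alkynol comes from an (S)-β-aryl-γ-butyrolactone by one-pot DIBAL-H reduction and Ohira–Bestmann homologation.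
- The lactone comes from Rh/(S)-BINAP 1,4-addition of the tetramethoxyphenylboronic acid to furan-2(5H)-one; this sets the only stereocentre (C3 of the target).
- Ring order: B is bought as the arene; a temporary lactone carries the stereocentre; A and C form together in the last step.

Assumption: 1,2,3,4-tetramethoxybenzene, furan-2(5H)-one and methyl methoxyacetate are taken as commercial; (S)-BINAP is assigned to the (S)-lactone by the usual cyclic-enone model, and the ligand antipode would be used if analysis showed the opposite sense.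

**Route**

Step 1
Reactants: 1 1,2,3,4-tetramethoxybenzene
Product: 3 (2,3,4,5-tetramethoxyphenyl)boronic acid, via aryllithium 2 (not isolated)
Conditions: n-BuLi, TMEDA, THF, 0 °C → rt; B(OiPr)3, −78 °C → rt; 1 M HCl, 0 °C
Reagents that add atoms: triisopropyl borate CC(C)OB(OC(C)C)OC(C)C; water O
Why: Methoxy-directed ortho-lithiation (the two free ring positions are equivalent) followed by electrophilic borylation and hydrolysis gives the boronic acid.

Step 2
Reactants: 3 (2,3,4,5-tetramethoxyphenyl)boronic acid; 4 furan-2(5H)-one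
Product: 5 (4S)-4-(2,3,4,5-tetramethoxyphenyl)dihydrofuran-2(3H)-one
Conditions: [Rh(OH)((S)-BINAP)]2 (1.5 mol %), 3 (2 equiv), dioxane/H2O 10:1, 40 °C
Reagents that add atoms: none
Why: Hayashi–Miyaura asymmetric 1,4-addition: the aryl–Rh(I)/(S)-BINAP species carbometalates one enantioface of the butenolide and the oxa-π-allyl rhodium is protonated by water, setting C4 as (S), which becomes C3 of the target.

Step 3
Reactants: 5 (4S)-4-(2,3,4,5-tetramethoxyphenyl)dihydrofuran-2(3H)-one
Product: 7 (2S)-2-(2,3,4,5-tetramethoxyphenyl)pent-4-yn-1-ol, via lactol 6 (not isolated)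
Conditions: DIBAL-H (1.1 equiv), CH2Cl2, −78 °C; then MeOH, K2CO3, Ohira–Bestmann reagent, −78 °C → rt
Reagents that add atoms: dimethyl (1-diazo-2-oxopropyl)phosphonate CC(=O)C(=[N+]=[N-])P(=O)(OC)OC
Why: DIBAL-H stops at the lactolate at −78 °C, and the open hydroxy-aldehyde form of the lactol undergoes Seyferth–Gilbert (Ohira–Bestmann) homologation to the terminal alkyne; the stereocentre is β to the aldehyde and cannot enolise.

Step 4
Reactants: 8 methyl methoxyacetate
Product: 10 methyl 2-methoxy-3-oxobutanoate, via lithium enolate 9 (not isolated)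
Conditions: LDA, THF, −78 °C; MeC(O)N(OMe)Me, −78 → 0 °C; aq NH4Cl
Reagents that add atoms: N-methoxy-N-methylacetamide CC(=O)N(C)OC
Why: Crossed Claisen-type C-acylation of the chelated glycolate ester enolate by a Weinreb amide, whose stable tetrahedral adduct prevents over-acylation and proton transfer; the α-carbon is racemic and becomes sp2 later.

Step 5
Reactants: 7 (2S)-2-(2,3,4,5-tetramethoxyphenyl)pent-4-yn-1-ol; 10 methyl 2-methoxy-3-oxobutanoate
Product: 11 (2S)-2-(2,3,4,5-tetramethoxyphenyl)pent-4-yn-1-yl 2-methoxy-3-oxobutanoate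
Conditions: 10 (1.5 equiv), DMAP (0.2 equiv), toluene, reflux, 4 Å MS (removal of MeOH)
Reagents that add atoms: none
Why: β-Keto ester transesterification (DMAP-catalysed, acylketene pathway) is driven by removal of methanol and leaves the alkyne, the aryl ethers and the stereocentre untouched.

Step 6
Reactants: 11 (2S)-2-(2,3,4,5-tetramethoxyphenyl)pent-4-yn-1-yl 2-methoxy-3-oxobutanoate
Product: 15 (3S)-8-methoxy-3-(2,3,4,5-tetramethoxyphenyl)chroman-7-ol, via bis-silyl diene 12 (not isolated), via cycloadduct 13 (not isolated), via aryl silyl ether 14 (not isolated)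
Conditions: TBSOTf (2.4 equiv), Et3N (4 equiv), Et2O, 0 °C → rt; filter, concentrate; o-dichlorobenzene (0.01 M), 180 °C, sealed tube; then HF·pyridine, THF, 0 °C
Reagents that add atoms: none
Why: Proposed new method: soft double enolisation converts the β-keto ester into the Chan-type diene 12, whose ketene-acetal oxygen is the tether (so there is no ester s-trans penalty), and a type-1 intramolecular Diels–Alder reaction onto the unactivated terminal alkyne (four-atom tether, helped by the C3 aryl substituent) forms the carbocycle and the pyran together as 1,4-cyclohexadiene 13, which aromatises irreversibly by 1,4-elimination of silanol (silanolate is the better leaving group, so the ring oxygen stays) before fluoride frees the C7 phenol; the closest known reaction types are the intermolecular Diels–Alder benzannulation of Chan/Brassard dienes with alkynes to resorcinol ethers and the thermal intramolecular Diels–Alder reaction of 1,3-dien-9-ynes; C3 is a spectator and no new stereocentre survives.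

**Compound list**

1 | 1,2,3,4-tetramethoxybenzene | COc1ccc(OC)c(OC)c1OC | starting material
2 | (2,3,4,5-tetramethoxyphenyl)lithium | [Li]c1cc(OC)c(OC)c(OC)c1OC | intermediate
3 | (2,3,4,5-tetramethoxyphenyl)boronic acid | OB(O)c1cc(OC)c(OC)c(OC)c1OC | intermediate
4 | furan-2(5H)-one | O=C1OCC=C1 | starting material
5 | (4S)-4-(2,3,4,5-tetramethoxyphenyl)dihydrofuran-2(3H)-one | O=C1C[C@@H](c2cc(OC)c(OC)c(OC)c2OC)CO1 | intermediate
6 | (4S)-4-(2,3,4,5-tetramethoxyphenyl)tetrahydrofuran-2-ol (lactol, both anomers) | OC1C[C@@H](c2cc(OC)c(OC)c(OC)c2OC)CO1 | intermediate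
7 | (2S)-2-(2,3,4,5-tetramethoxyphenyl)pent-4-yn-1-ol | OC[C@@H](CC#C)c1cc(OC)c(OC)c(OC)c1OC | intermediate
8 | methyl methoxyacetate | COCC(=O)OC | starting material
9 | lithium enolate of methyl methoxyacetate | [Li]OC(OC)=COC | intermediate
10 | methyl 2-methoxy-3-oxobutanoate (racemic) | COC(C(C)=O)C(=O)OC | intermediate
11 | (2S)-2-(2,3,4,5-tetramethoxyphenyl)pent-4-yn-1-yl 2-methoxy-3-oxobutanoate (α-carbon epimers) | CC(=O)C(OC)C(=O)OC[C@@H](CC#C)c1cc(OC)c(OC)c(OC)c1OC | intermediate
12 | 1,3-bis(tert-butyldimethylsilyloxy)-2-methoxy-1-[(2S)-2-(2,3,4,5-tetramethoxyphenyl)pent-4-yn-1-yloxy]buta-1,3-diene (ketene-acetal geometry undefined) | C=C(O[Si](C)(C)C(C)(C)C)C(OC)=C(O[Si](C)(C)C(C)(C)C)OC[C@@H](CC#C)c1cc(OC)c(OC)c(OC)c1OC | intermediate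
13 | (3S)-7,8a-bis(tert-butyldimethylsilyloxy)-8-methoxy-3-(2,3,4,5-tetramethoxyphenyl)-3,4,6,8a-tetrahydro-2H-chromene (both C8a epimers) | COC1=C(O[Si](C)(C)C(C)(C)C)CC=C2C[C@@H](c3cc(OC)c(OC)c(OC)c3OC)COC12O[Si](C)(C)C(C)(C)C | intermediate
14 | (3S)-7-(tert-butyldimethylsilyloxy)-8-methoxy-3-(2,3,4,5-tetramethoxyphenyl)chroman | COc1c(O[Si](C)(C)C(C)(C)C)ccc2C[C@@H](c3cc(OC)c(OC)c(OC)c3OC)COc12 | intermediate
15 | (3S)-8-methoxy-3-(2,3,4,5-tetramethoxyphenyl)chroman-7-ol (CNP0152490.1) | COc1cc([C@H]2COc3c(ccc(O)c3OC)C2)c(OC)c(OC)c1OC | target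

**Totals and risks**

Total step count: 6. Longest linear sequence: 5 (steps 1, 2, 3, 5, 6); step 4 is a one-step side branch.

Steps most likely to fail:

1. Step 6. The alkyne is unactivated, the tether has four atoms, and the bis-silyl ketene-acetal diene must survive about 180 °C. Fallback, setting out from 7 and returning at 15: lower the dienophile LUMO with a traceless bromine. The dianion of 7 (n-BuLi, 2.1 equiv, THF, −78 °C) is quenched with NBS to give (2S)-5-bromo-2-(2,3,4,5-tetramethoxyphenyl)pent-4-yn-1-ol F1. Transesterification with 10 as in step 5 gives (2S)-5-bromo-2-(2,3,4,5-tetramethoxyphenyl)pent-4-yn-1-yl 2-methoxy-3-oxobutanoate F2. TBSOTf/Et3N gives the bromoalkyne bis-silyl diene F3, which should cyclise at about 110–130 °C to the 5-bromo cycloadduct F4. This aromatises to the 5-bromo aryl silyl ether F5, and HF·pyridine gives (3S)-5-bromo-8-methoxy-3-(2,3,4,5-tetramethoxyphenyl)chroman-7-ol F6. Hydrogenolysis (H2, Pd/C, K2CO3, MeOH) removes the bromine and gives 15.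

2. Step 2. The boronic acid is ortho-substituted and very electron-rich (prone to protodeboronation), and the butenolide is a sluggish, base-sensitive acceptor. Fallback, setting out from 3 and returning at 5: Suzuki coupling of 3 with purchased 4-bromofuran-2(5H)-one (Pd(PPh3)4, K2CO3, dioxane/H2O, 80 °C) gives the achiral butenolide 4-(2,3,4,5-tetramethoxyphenyl)furan-2(5H)-one F7. The stereocentre is then set by copper hydride asymmetric conjugate reduction (Cu(OAc)2, p-Tol-BINAP in the antipode that gives (S), PMHS, t-BuOH, toluene), which delivers 5.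

3. Step 3. In the one-pot sequence the lactolate may over-reduce, or the closed lactol may react slowly with the diazophosphonate. Fallback, setting out from 5 and returning at 7: the lactol 6 is isolated after the DIBAL-H reduction. Wittig chloromethylenation (Ph3P=CHCl from (chloromethyl)triphenylphosphonium chloride and KOtBu, THF, 0 °C) gives (2S)-5-chloro-2-(2,3,4,5-tetramethoxyphenyl)pent-4-en-1-ol F8 as an E/Z mixture. Excess LDA (THF, −78 → 0 °C) dehydrochlorinates it to 7.

**Further compounds**

F1 | step 6 | (2S)-5-bromo-2-(2,3,4,5-tetramethoxyphenyl)pent-4-yn-1-ol | OC[C@@H](CC#CBr)c1cc(OC)c(OC)c(OC)c1OC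
F2 | step 6 | (2S)-5-bromo-2-(2,3,4,5-tetramethoxyphenyl)pent-4-yn-1-yl 2-methoxy-3-oxobutanoate | CC(=O)C(OC)C(=O)OC[C@@H](CC#CBr)c1cc(OC)c(OC)c(OC)c1OC
F3 | step 6 | bromoalkyne bis-silyl diene | C=C(O[Si](C)(C)C(C)(C)C)C(OC)=C(O[Si](C)(C)C(C)(C)C)OC[C@@H](CC#CBr)c1cc(OC)c(OC)c(OC)c1OC
F4 | step 6 | 5-bromo cycloadduct | COC1=C(O[Si](C)(C)C(C)(C)C)CC(Br)=C2C[C@@H](c3cc(OC)c(OC)c(OC)c3OC)COC12O[Si](C)(C)C(C)(C)C
F5 | step 6 | 5-bromo aryl silyl ether | COc1c(O[Si](C)(C)C(C)(C)C)cc(Br)c2C[C@@H](c3cc(OC)c(OC)c(OC)c3OC)COc12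
F6 | step 6 | (3S)-5-bromo-8-methoxy-3-(2,3,4,5-tetramethoxyphenyl)chroman-7-ol | COc1c(O)cc(Br)c2C[C@@H](c3cc(OC)c(OC)c(OC)c3OC)COc12
F7 | step 2 | 4-(2,3,4,5-tetramethoxyphenyl)furan-2(5H)-one | O=C1OCC(c2cc(OC)c(OC)c(OC)c2OC)=C1
F8 | step 3 | (2S)-5-chloro-2-(2,3,4,5-tetramethoxyphenyl)pent-4-en-1-ol (E/Z) | OC[C@@H](CC=CCl)c1cc(OC)c(OC)c(OC)c1OC
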